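**Retrosynthetic overview**

1. Target 27 ⇐ 26: the butenolide is made last, by ring-closing metathesis (C-11=C-12) across a 15-membered α-methylene keto-lactone.
2. 26 ⇐ seco aldehyde 25: the key C-9–C-10 bond comes from a carbene-derived acyl anion at C-9 that attacks the 2-(bromomethyl)acrylate ester on O-13 (conjugate addition, bromide loss), closing the 15-membered ring.
3. 25 ⇐ alcohol 23 + 2-(bromomethyl)acrylic acid; 23 ⇐ vinyl carbinol 21 + (S)-3-methylhex-5-enal 8 by E-selective cross-metathesis (C-4=C-5).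
4. 21 ⇐ Evans syn-aldol (C-13, C-14), D-proline acetone aldol (C-1), chelation-controlled vinyl Grignard addition (C-3); 8 ⇐ auxiliary-controlled conjugate allylation (C-7).
5. Ring order: 15-membered keto-lactone first, then the butenolide, which turns it into the 14-membered carbocycle of the target.

Assumption: ring carbons are called C-1 to C-14 in the order of the SMILES (C-1 CHOAc, C-3 C(OH)Me, C-7 CHMe, C-9 ketone, C-11=C-12 butenolide alkene, C-13 CH–O, C-14 CH–iPr), and imide 9 is bought as such.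

**Route**

Step 1
Reactants: 1 (S)-4-benzyloxazolidin-2-one; 2 (E)-but-2-enoyl chloride
Product: 4 (S)-4-benzyl-3-[(E)-but-2-enoyl]oxazolidin-2-one, via N-lithio oxazolidinone 3 (not isolated)
Conditions: n-BuLi, THF, −78 °C; then 2, −78 → 0 °C
Reagents that add atoms: none
Why: N-Acylation of the lithiated oxazolidinone with an acid chloride (standard preparation of Evans N-enoyl imides) is fast at −78 °C and creates no stereocentre.

Step 2
Reactants: 4 (S)-4-benzyl-3-[(E)-but-2-enoyl]oxazolidin-2-one; 5 allylmagnesium bromide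
Product: 6 (S)-4-benzyl-3-[(3S)-3-methylhex-5-enoyl]oxazolidin-2-one
Conditions: CuBr·SMe2 (1.1 equiv), 5 (1.1 equiv), THF/Me2S, −78 °C; then 4, −78 → −40 °C; aq NH4Cl
Reagents that add atoms: none
Why: Auxiliary-controlled conjugate addition of an allylcopper reagent: in the magnesium-chelated s-cis N-enoyl imide the benzyl group blocks one face of the β-carbon, so allyl adds to the other and sets the (3S) methyl stereocentre (C-7).

Step 3
Reactants: 6 (S)-4-benzyl-3-[(3S)-3-methylhex-5-enoyl]oxazolidin-2-one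
Product: 7 (S)-3-methylhex-5-en-1-ol
Conditions: LiBH4, H2O (1 equiv), Et2O, 0 °C
Reagents that add atoms: none
Why: Reductive cleavage of the N-acyl oxazolidinone with LiBH4 (hydride reduction) gives the primary alcohol and releases the auxiliary without touching the alkene or the β-stereocentre.

Step 4
Reactants: 7 (S)-3-methylhex-5-en-1-ol
Product: 8 (S)-3-methylhex-5-enal
Conditions: Dess–Martin periodinane, pyridine, CH2Cl2, 0 °C → rt
Reagents that add atoms: none
Why: Dess–Martin oxidation stops at the aldehyde under near-neutral conditions, and the stereocentre is β to the carbonyl so it cannot epimerise.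

Step 5
Reactants: 9 (S)-4-benzyl-3-(3-methylbutanoyl)oxazolidin-2-one; 10 (E)-but-2-enal
Product: 12 (S)-4-benzyl-3-[(2S,3R,4E)-3-hydroxy-2-(propan-2-yl)hex-4-enoyl]oxazolidin-2-one, via dibutylboron Z-enolate 11 (not isolated)
Conditions: Bu2BOTf, iPr2NEt, CH2Cl2, 0 °C; then 10, −78 → 0 °C; then H2O2, MeOH, pH 7 buffer, 0 °C
Reagents that add atoms: none
Why: Evans syn-aldol reaction: the Z-boron enolate adds 1,2 to the enal through a Zimmerman–Traxler chair on the face away from the benzyl group, which sets the 2,3-syn (2S,3R) pair (C-14 and C-13).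

Step 6
Reactants: 12 (S)-4-benzyl-3-[(2S,3R,4E)-3-hydroxy-2-(propan-2-yl)hex-4-enoyl]oxazolidin-2-one
Product: 13 (S)-4-benzyl-3-[(2S,3R,4E)-2-(propan-2-yl)-3-[(triethylsilyl)oxy]hex-4-enoyl]oxazolidin-2-one
Conditions: TESOTf, 2,6-lutidine, CH2Cl2, −78 °C
Reagents that add atoms: triethylsilyl trifluoromethanesulfonate, CC[Si](CC)(CC)OS(=O)(=O)C(F)(F)F
Why: Silyl ether formation with a silyl triflate and 2,6-lutidine is reliable on hindered secondary alcohols and masks the C-13 hydroxyl until the acrylate is introduced.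

Step 7
Reactants: 13 (S)-4-benzyl-3-[(2S,3R,4E)-2-(propan-2-yl)-3-[(triethylsilyl)oxy]hex-4-enoyl]oxazolidin-2-one
Product: 14 (2R,3R,4E)-2-(propan-2-yl)-3-[(triethylsilyl)oxy]hex-4-en-1-ol
Conditions: LiBH4, MeOH (1 equiv), THF, 0 °C
Reagents that add atoms: none
Why: Reductive auxiliary removal with LiBH4 (hydride reduction of the imide) gives the primary alcohol, with the silyl ether preventing retro-aldol cleavage and the α-stereocentre untouched.

Step 8
Reactants: 14 (2R,3R,4E)-2-(propan-2-yl)-3-[(triethylsilyl)oxy]hex-4-en-1-ol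
Product: 15 (2S,3R,4E)-2-(propan-2-yl)-3-[(triethylsilyl)oxy]hex-4-enal
Conditions: Dess–Martin periodinane, pyridine, CH2Cl2, 0 °C
Reagents that add atoms: none
Why: Pyridine-buffered Dess–Martin oxidation gives the α-branched aldehyde without epimerisation or silyl migration.

Step 9
Reactants: 15 (2S,3R,4E)-2-(propan-2-yl)-3-[(triethylsilyl)oxy]hex-4-enal; 16 acetone
Product: 17 (4S,5R,6R,7E)-4-hydroxy-5-(propan-2-yl)-6-[(triethylsilyl)oxy]non-7-en-2-one
Conditions: D-proline (30 mol %), DMSO/acetone 4:1, rt, 48 h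
Reagents that add atoms: none
Why: Proline-catalysed direct aldol reaction (enamine catalysis): D-proline sends the acetone enamine to the aldehyde face opposite to the one used by L-proline (which gives R carbinols from α-branched aldehydes), and this catalyst control is matched with Felkin–Anh attack anti to the silyloxy-bearing branch, setting (4S) (C-1).

Step 10
Reactants: 17 (4S,5R,6R,7E)-4-hydroxy-5-(propan-2-yl)-6-[(triethylsilyl)oxy]non-7-en-2-one; 18 vinylmagnesium bromide
Product: 20 (3S,5S,6R,7R,8E)-3-methyl-6-(propan-2-yl)-7-[(triethylsilyl)oxy]deca-1,8-diene-3,5-diol, via bromomagnesium alkoxide 19 (not isolated)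
Conditions: 18 (3.5 equiv), CH2Cl2/THF, −78 °C; aq NH4Cl
Reagents that add atoms: none
Why: Chelation-controlled Grignard addition (Cram chelate model): the first equivalent forms the bromomagnesium alkoxide, which binds the ketone in a six-membered chelate so that vinyl adds axially, anti to the ring substituent, giving the 3,5-anti diol with the (3S) tertiary carbinol (C-3); the minor 3-epimer is removed by chromatography.

Step 11
Reactants: 20 (3S,5S,6R,7R,8E)-3-methyl-6-(propan-2-yl)-7-[(triethylsilyl)oxy]deca-1,8-diene-3,5-diol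
Product: 21 (3S,5S,6R,7R,8E)-3-hydroxy-3-methyl-6-(propan-2-yl)-7-[(triethylsilyl)oxy]deca-1,8-dien-5-yl acetate
Conditions: Ac2O, pyridine, DMAP (5 mol %), CH2Cl2, 0 °C
Reagents that add atoms: acetic anhydride, CC(=O)OC(C)=O
Why: Acetylation (nucleophilic catalysis by DMAP) takes place only at the secondary hydroxyl because the tertiary allylic one is far more hindered, so the C-1 acetate of the target is installed without a protecting group.

Step 12
Reactants: 21 (3S,5S,6R,7R,8E)-3-hydroxy-3-methyl-6-(propan-2-yl)-7-[(triethylsilyl)oxy]deca-1,8-dien-5-yl acetate; 8 (S)-3-methylhex-5-enal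
Product: 22 (3S,5E,7S,9S,10R,11R,12E)-7-hydroxy-3,7-dimethyl-1-oxo-10-(propan-2-yl)-11-[(triethylsilyl)oxy]tetradeca-5,12-dien-9-yl acetate
Conditions: second-generation Hoveyda–Grubbs catalyst RuCl2(H2IMes)(=CH-C6H4-2-OiPr) (5 mol %), 8 (2.5 equiv), CH2Cl2, 40 °C
Reagents that add atoms: none
Why: Olefin cross-metathesis of a terminal alkene with a free tertiary allylic alcohol is selective for the cross product and gives the E-alkene, while the internal propenyl group flanked by a branched silyloxy carbon reacts much more slowly; no stereocentre is touched.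

Step 13
Reactants: 22 (3S,5E,7S,9S,10R,11R,12E)-7-hydroxy-3,7-dimethyl-1-oxo-10-(propan-2-yl)-11-[(triethylsilyl)oxy]tetradeca-5,12-dien-9-yl acetate
Product: 23 (3S,5E,7S,9S,10S,11R,12E)-7,11-dihydroxy-3,7-dimethyl-1-oxo-10-(propan-2-yl)tetradeca-5,12-dien-9-yl acetate
Conditions: HF·pyridine, pyridine, THF, 0 °C
Reagents that add atoms: none
Why: Fluoride-mediated desilylation in pyridine-buffered HF removes the triethylsilyl ether without acetyl migration or damage to the aldehyde and the tertiary allylic alcohol.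

Step 14
Reactants: 23 (3S,5E,7S,9S,10S,11R,12E)-7,11-dihydroxy-3,7-dimethyl-1-oxo-10-(propan-2-yl)tetradeca-5,12-dien-9-yl acetate; 24 2-(bromomethyl)prop-2-enoic acid
Product: 25 (3S,5E,7S,9S,10R,11R,12E)-9-(acetyloxy)-7-hydroxy-3,7-dimethyl-1-oxo-10-(propan-2-yl)tetradeca-5,12-dien-11-yl 2-(bromomethyl)prop-2-enoate
Conditions: DCC, DMAP (10 mol %), CH2Cl2, 0 °C → rt
Reagents that add atoms: none
Why: Steglich esterification (carbodiimide activation) acylates the only free secondary hydroxyl, the tertiary one being inert, with retention at C-13 and places the allylic bromide acceptor next to it.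

Step 15
Reactants: 25 (3S,5E,7S,9S,10R,11R,12E)-9-(acetyloxy)-7-hydroxy-3,7-dimethyl-1-oxo-10-(propan-2-yl)tetradeca-5,12-dien-11-yl 2-(bromomethyl)prop-2-enoate
Product: 26 (7S,9E,11S,13S,14R,15R)-11-hydroxy-7,11-dimethyl-3-methylidene-2,5-dioxo-14-(propan-2-yl)-15-[(1E)-prop-1-en-1-yl]-1-oxacyclopentadec-9-en-13-yl acetate
Conditions: 3-benzyl-5-(2-hydroxyethyl)-4-methylthiazolium chloride (30 mol %), K2CO3 (2 equiv), 1,4-dioxane, 70 °C, syringe-pump addition of 25 over 12 h (final 2 mM)
Reagents that add atoms: none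
Why: Proposed new method: the thiazol-2-ylidene adds to the C-9 aldehyde to give a Breslow intermediate (acyl anion equivalent) that attacks a CH2 terminus of the 2-(bromomethyl)acrylate in a Stetter-type conjugate addition, the ester enolate then expels bromide (E1cB) and regenerates the carbene, so C-9 and C-10, both natural acceptor carbons, are joined, both CH2 termini lead to the same product, no stereocentre is formed and high dilution favours the 15-membered ring; the closest known reactions are the Stetter reaction of aliphatic aldehydes with acrylates and carbene-catalysed couplings of aldehydes with activated alkyl bromides.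

Step 16
Reactants: 26 (7S,9E,11S,13S,14R,15R)-11-hydroxy-7,11-dimethyl-3-methylidene-2,5-dioxo-14-(propan-2-yl)-15-[(1E)-prop-1-en-1-yl]-1-oxacyclopentadec-9-en-13-yl acetate
Product: 27 CNP0200490.2, (5S,7E,9S,11S,12R,13R)-9-hydroxy-5,9-dimethyl-3,15-dioxo-12-(propan-2-yl)-14-oxabicyclo[11.2.1]hexadeca-1(16),7-dien-11-yl acetate
Conditions: second-generation Hoveyda–Grubbs catalyst RuCl2(H2IMes)(=CH-C6H4-2-OiPr) (10 mol %), toluene, 80 °C, 1 mM
Reagents that add atoms: none
Why: Ring-closing metathesis between the 1,1-disubstituted acrylate alkene and the propenyl group releases propene and closes the five-membered butenolide, the fastest ring to form, which turns the 15-membered lactone into the 14-membered carbocycle without touching the E-alkene or any stereocentre.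

**Compound list**

1 | (S)-4-benzyloxazolidin-2-one | O=C1N[C@@H](Cc2ccccc2)CO1 | starting material
2 | (E)-but-2-enoyl chloride | C/C=C/C(Cl)=O | starting material
3 | lithium (S)-4-benzyl-2-oxooxazolidin-3-ide | [Li]N1[C@@H](Cc2ccccc2)COC1=O | intermediate
4 | (S)-4-benzyl-3-[(E)-but-2-enoyl]oxazolidin-2-one | C/C=C/C(=O)N1[C@@H](Cc2ccccc2)COC1=O | intermediate
5 | allylmagnesium bromide | C=CC[Mg]Br | starting material
6 | (S)-4-benzyl-3-[(3S)-3-methylhex-5-enoyl]oxazolidin-2-one | C=CC[C@H](C)CC(=O)N1[C@@H](Cc2ccccc2)COC1=O | intermediate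
7 | (S)-3-methylhex-5-en-1-ol | C=CC[C@H](C)CCO | intermediate
8 | (S)-3-methylhex-5-enal | C=CC[C@H](C)CC=O | intermediate
9 | (S)-4-benzyl-3-(3-methylbutanoyl)oxazolidin-2-one | CC(C)CC(=O)N1[C@@H](Cc2ccccc2)COC1=O | starting material
10 | (E)-but-2-enal | C/C=C/C=O | starting material
11 | (S)-4-benzyl-3-[(1Z)-1-(dibutylboranyloxy)-3-methylbut-1-en-1-yl]oxazolidin-2-one (boron enolate of 9) | CCCCB(CCCC)O/C(=C\C(C)C)N1[C@@H](Cc2ccccc2)COC1=O | intermediate
12 | (S)-4-benzyl-3-[(2S,3R,4E)-3-hydroxy-2-(propan-2-yl)hex-4-enoyl]oxazolidin-2-one | C/C=C/[C@@H](O)[C@@H](C(=O)N1[C@@H](Cc2ccccc2)COC1=O)C(C)C | intermediate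
13 | (S)-4-benzyl-3-[(2S,3R,4E)-2-(propan-2-yl)-3-[(triethylsilyl)oxy]hex-4-enoyl]oxazolidin-2-one | C/C=C/[C@@H](O[Si](CC)(CC)CC)[C@@H](C(=O)N1[C@@H](Cc2ccccc2)COC1=O)C(C)C | intermediate
14 | (2R,3R,4E)-2-(propan-2-yl)-3-[(triethylsilyl)oxy]hex-4-en-1-ol | C/C=C/[C@@H](O[Si](CC)(CC)CC)[C@@H](CO)C(C)C | intermediate
15 | (2S,3R,4E)-2-(propan-2-yl)-3-[(triethylsilyl)oxy]hex-4-enal | C/C=C/[C@@H](O[Si](CC)(CC)CC)[C@@H](C=O)C(C)C | intermediate
16 | acetone | CC(C)=O | starting material
17 | (4S,5R,6R,7E)-4-hydroxy-5-(propan-2-yl)-6-[(triethylsilyl)oxy]non-7-en-2-one | C/C=C/[C@@H](O[Si](CC)(CC)CC)[C@@H]([C@@H](O)CC(C)=O)C(C)C | intermediate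
18 | vinylmagnesium bromide | C=C[Mg]Br | starting material
19 | bromomagnesium 4-alkoxide of 17 | C/C=C/[C@@H](O[Si](CC)(CC)CC)[C@@H]([C@@H](O[Mg]Br)CC(C)=O)C(C)C | intermediate
20 | (3S,5S,6R,7R,8E)-3-methyl-6-(propan-2-yl)-7-[(triethylsilyl)oxy]deca-1,8-diene-3,5-diol | C/C=C/[C@@H](O[Si](CC)(CC)CC)[C@@H]([C@@H](O)C[C@](C)(O)C=C)C(C)C | intermediate
21 | (3S,5S,6R,7R,8E)-3-hydroxy-3-methyl-6-(propan-2-yl)-7-[(triethylsilyl)oxy]deca-1,8-dien-5-yl acetate | C/C=C/[C@@H](O[Si](CC)(CC)CC)[C@@H]([C@@H](OC(C)=O)C[C@](C)(O)C=C)C(C)C | intermediate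
22 | (3S,5E,7S,9S,10R,11R,12E)-7-hydroxy-3,7-dimethyl-1-oxo-10-(propan-2-yl)-11-[(triethylsilyl)oxy]tetradeca-5,12-dien-9-yl acetate | C/C=C/[C@@H](O[Si](CC)(CC)CC)[C@@H]([C@@H](OC(C)=O)C[C@](C)(O)/C=C/C[C@H](C)CC=O)C(C)C | intermediate
23 | (3S,5E,7S,9S,10S,11R,12E)-7,11-dihydroxy-3,7-dimethyl-1-oxo-10-(propan-2-yl)tetradeca-5,12-dien-9-yl acetate | C/C=C/[C@@H](O)[C@@H]([C@@H](OC(C)=O)C[C@](C)(O)/C=C/C[C@H](C)CC=O)C(C)C | intermediate
24 | 2-(bromomethyl)prop-2-enoic acid | C=C(CBr)C(=O)O | starting material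
25 | (3S,5E,7S,9S,10R,11R,12E)-9-(acetyloxy)-7-hydroxy-3,7-dimethyl-1-oxo-10-(propan-2-yl)tetradeca-5,12-dien-11-yl 2-(bromomethyl)prop-2-enoate | C/C=C/[C@@H](OC(=O)C(=C)CBr)[C@@H]([C@@H](OC(C)=O)C[C@](C)(O)/C=C/C[C@H](C)CC=O)C(C)C | intermediate
26 | (7S,9E,11S,13S,14R,15R)-11-hydroxy-7,11-dimethyl-3-methylidene-2,5-dioxo-14-(propan-2-yl)-15-[(1E)-prop-1-en-1-yl]-1-oxacyclopentadec-9-en-13-yl acetate | CC(=O)O[C@H]1C[C@](C)(O)/C=C/C[C@H](C)CC(=O)CC(=C)C(=O)O[C@H](/C=C/C)[C@@H]1C(C)C | intermediate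
27 | CNP0200490.2, (5S,7E,9S,11S,12R,13R)-9-hydroxy-5,9-dimethyl-3,15-dioxo-12-(propan-2-yl)-14-oxabicyclo[11.2.1]hexadeca-1(16),7-dien-11-yl acetate | CC(=O)O[C@H]1C[C@](C)(O)/C=C/C[C@H](C)CC(=O)CC2=C[C@@H](OC2=O)[C@@H]1C(C)C | target

**Step count**

Total: 16 steps (steps 1–4 make aldehyde 8; steps 5–16 run from imide 9 to the target).
Longest linear sequence: 12 steps (steps 5–16).

**Steps most likely to fail, and fallbacks**

Step 15. The carbene-catalysed closure of a 15-membered ring from an aliphatic aldehyde is untested; acyloin or aldol side reactions, oligomers, or base-induced isomerisation of the α-methylene keto ester into conjugation could take over. The fallback keeps the same C-9–C-10 bond but makes it between two molecules and closes the ring at the lactone C–O bond instead. Acid 24 is esterified (allyl alcohol, DCC, DMAP cat.) to allyl 2-(bromomethyl)prop-2-enoate F1. F1 is coupled at 0.3 M with hydroxy aldehyde 23 under the thiazolium/K2CO3 conditions to give open-chain keto allyl ester F2. Pd(PPh3)4 and morpholine then free seco acid F3. Yamaguchi macrolactonisation (2,4,6-trichlorobenzoyl chloride, Et3N; then DMAP, toluene, 1 mM, 60 °C) onto the secondary allylic hydroxyl returns to 26.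

Step 16. Metathesis across the macrocycle to a bridged butenolide may be slow, and the catalyst may instead open the ring at the C-4=C-5 alkene. The fallback reverses the order of the two ring closures and sets out from 25. Treating 25 first with the Hoveyda–Grubbs catalyst closes the butenolide on the open chain, where it is unstrained, to give bromomethyl butenolide aldehyde F4. The carbene-catalysed acyl-anion alkylation is then run last, displacing the allylic bromide at the exocyclic CH2, and closes the 14-membered ring to give 27 directly. This order risks attack at the ring β-carbon and epimerisation at C-13, which is why it is not the first choice.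

Step 10. The 1,3-induction from a free β-hydroxyl in the vinyl Grignard addition may give a poor anti:syn ratio at the tertiary carbinol. The fallback takes the C-3 stereocentre from a reagent and sets C-1 from it, starting from aldehyde 15. Propane-1,3-dithiol with MgBr2·OEt2 converts 15 into dithiane F5. Its 2-lithio derivative (t-BuLi, THF/HMPA, −78 °C) opens (R)-2-methyl-2-vinyloxirane at CH2 to give hydroxy dithiane F6. MeI and CaCO3 in aqueous MeCN unmask β-hydroxy ketone F7. Hydroxyl-directed 1,3-anti reduction with Me4NBH(OAc)3 (MeCN/AcOH, −30 °C) then gives diol 20.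

**Further compounds**

F1 | step 15 | allyl 2-(bromomethyl)prop-2-enoate | C=CCOC(=O)C(=C)CBr
F2 | step 15 | prop-2-en-1-yl (6S,8E,10S,12S,13S,14R,15E)-12-(acetyloxy)-10,14-dihydroxy-6,10-dimethyl-2-methylidene-4-oxo-13-(propan-2-yl)heptadeca-8,15-dienoate | C/C=C/[C@@H](O)[C@@H]([C@@H](OC(C)=O)C[C@](C)(O)/C=C/C[C@H](C)CC(=O)CC(=C)C(=O)OCC=C)C(C)C
F3 | step 15 | (6S,8E,10S,12S,13S,14R,15E)-12-(acetyloxy)-10,14-dihydroxy-6,10-dimethyl-2-methylidene-4-oxo-13-(propan-2-yl)heptadeca-8,15-dienoic acid | C/C=C/[C@@H](O)[C@@H]([C@@H](OC(C)=O)C[C@](C)(O)/C=C/C[C@H](C)CC(=O)CC(=C)C(=O)O)C(C)C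
F4 | step 16 | (3S,5E,7S,9S,10R)-10-[(2R)-4-(bromomethyl)-5-oxo-2,5-dihydrofuran-2-yl]-7-hydroxy-3,7,11-trimethyl-1-oxododec-5-en-9-yl acetate | BrCC1=C[C@@H](OC1=O)[C@@H]([C@@H](OC(C)=O)C[C@](C)(O)/C=C/C[C@H](C)CC=O)C(C)C
F5 | step 10 | 2-[(3S,4R,5E)-2-methyl-4-[(triethylsilyl)oxy]hept-5-en-3-yl]-1,3-dithiane | C/C=C/[C@@H](O[Si](CC)(CC)CC)[C@@H](C1SCCCS1)C(C)C
F6 | step 10 | (2S)-2-methyl-1-{2-[(3S,4R,5E)-2-methyl-4-[(triethylsilyl)oxy]hept-5-en-3-yl]-1,3-dithian-2-yl}but-3-en-2-ol | C/C=C/[C@@H](O[Si](CC)(CC)CC)[C@@H](C1(C[C@](C)(O)C=C)SCCCS1)C(C)C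
F7 | step 10 | (3S,6S,7R,8E)-3-hydroxy-3-methyl-6-(propan-2-yl)-7-[(triethylsilyl)oxy]deca-1,8-dien-5-one | C/C=C/[C@@H](O[Si](CC)(CC)CC)[C@@H](C(=O)C[C@](C)(O)C=C)C(C)C
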